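**Strategy**

Ring A of the decalin (C1–C4, C4a, C8a; C2 carries the ether oxygen, C4a the angular methyl) is read as a masked p-cresol, because its oxygenated C2 lies para to the methyl-bearing quaternary C4a. Everything rests on disconnecting C4a–C5 of ring B (C4a, C5–C8, C8a). The precursor is a p-cresol-type phenoxide whose meta benzylic chain carries the C7 stereocentre and a terminal bromide. One fluoride-triggered para-alkylative dearomatization closes ring B, converts the flat arene into the ring A dienone and sets the C4a quaternary centre from C7. Dissolving-metal reduction, equatorial methylation, SNAr O-arylation, allyl installation and Suzuki coupling then deliver the honokiol-type ether.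

Key step: step 5

Remark: locants follow decahydronaphthalene numbering of the terpenoid part (C2 ether carbon, C4a angular methyl carbon, C7 hydroxypropyl carbon, C8a ring-fusion CH); compounds 1, 2, 13 and 18 are taken to be catalogue chemicals.

**Route**

Step 1
Reactants: 1 5-hydroxy-2-methylbenzaldehyde; 2 3-(triphenyl-λ5-phosphanylidene)oxolan-2-one
Product: 3 (E)-3-[(5-hydroxy-2-methylphenyl)methylidene]oxolan-2-one
Conditions: toluene, 110 °C
Reagents that add atoms: none
Why: Wittig olefination with a stabilized lactone ylide, which should give the E arylidene lactone under thermodynamic control and tolerates the free phenol.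

Step 2
Reactants: 3 (E)-3-[(5-hydroxy-2-methylphenyl)methylidene]oxolan-2-one
Product: 4 (S)-3-[(5-hydroxy-2-methylphenyl)methyl]oxolan-2-one
Conditions: Ru(OAc)2[(R)-BINAP] (1 mol%), H2 (50 atm), MeOH, 50 °C
Reagents that add atoms: none
Why: Asymmetric hydrogenation of an α-arylidene-γ-butyrolactone with a BINAP–ruthenium catalyst, in which the lactone carbonyl binds the metal and the ligand decides the face of hydrogen delivery, setting the future C7 centre (S in the lactone); the ligand antipode is the one that delivers the S lactone, and the S ligand would be used if the sense proves opposite.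

Step 3
Reactants: 4 (S)-3-[(5-hydroxy-2-methylphenyl)methyl]oxolan-2-one
Product: 6 methyl (S)-4-bromo-2-[(5-hydroxy-2-methylphenyl)methyl]butanoate, via bromo acid 5 (not isolated)
Conditions: HBr (g), MeOH, 0 °C to rt
Reagents that add atoms: hydrogen bromide (Br); methanol (CO)
Why: Acid-mediated lactone opening by bromide at the O-alkyl carbon (SN2) followed by Fischer esterification, the classical conversion of a γ-butyrolactone into a γ-bromo ester, which should leave the α-stereocentre untouched.

Step 4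
Reactants: 6 methyl (S)-4-bromo-2-[(5-hydroxy-2-methylphenyl)methyl]butanoate
Product: 8 triethyl{3-[(2S)-4-bromo-2-{2-[(triethylsilyl)oxy]propan-2-yl}butyl]-4-methylphenoxy}silane, via bis(bromomagnesium) alkoxide 7 (not isolated)
Conditions: MeMgBr (3.5 equiv), Et2O–CH2Cl2, −20 to 0 °C; then 2,6-lutidine, TESOTf (4 equiv), −20 to 0 °C
Reagents that add atoms: methylmagnesium bromide (C[Mg]Br); triethylsilyl trifluoromethanesulfonate (CC[Si](CC)(CC)OS(=O)(=O)C(F)(F)F)
Why: Double Grignard addition to the ester gives the tertiary magnesium alkoxide, which is silylated in the same flask (together with the phenoxide) before it can displace the bromide to a tetrahydrofuran; no new stereocentre is formed.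

Step 5
Reactants: 8 triethyl{3-[(2S)-4-bromo-2-{2-[(triethylsilyl)oxy]propan-2-yl}butyl]-4-methylphenoxy}silane
Product: 10 (4aS,7R)-4a-methyl-7-{2-[(triethylsilyl)oxy]propan-2-yl}-5,6,7,8-tetrahydronaphthalen-2(4aH)-one, via tetrabutylammonium phenoxide 9 (not isolated)
Conditions: TBAF (1.05 equiv), THF (0.005 M), 0 °C then 66 °C
Reagents that add atoms: none
Why: One equivalent of fluoride at 0 °C cleaves only the aryl silyl ether, and the free tetrabutylammonium phenoxide 9 then attacks the primary bromide through its para carbon in an intramolecular SN2 reaction, a fluoride-triggered alkylative dearomatization of the Winstein–Masamune type. Ring B is closed by a 6-exo-tet displacement at C5, with C4a, C5, C6, C7, C8 and C8a passing through a chair-like transition state, and the arene becomes the cross-conjugated ring A dienone because the methyl group on C4a blocks rearomatization. The new quaternary centre C4a is controlled by the C7 stereocentre: the planarity of ring A forces the C4a methyl axial on the forming ring, so the chair that keeps the bulky silyloxypropyl group equatorial places that group cis to the methyl, as the target requires. The step needs para (C4a) over ortho (C1) C-alkylation and C- over O-alkylation: intramolecular O-alkylation would require a strained meta-bridged eight-membered ether and intermolecular O-alkylation is held back by high dilution, while the free phenoxide has its largest carbon coefficient para to oxygen at the methyl-activated C4a, whereas C1 is squeezed between the oxygen and the benzylic carbon. The tertiary silyl ether keeps the side-chain oxygen from closing a tetrahydrofuran onto the same bromide.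

Step 6
Reactants: 10 (4aS,7R)-4a-methyl-7-{2-[(triethylsilyl)oxy]propan-2-yl}-5,6,7,8-tetrahydronaphthalen-2(4aH)-one
Product: 11 (4aS,7R,8aS)-4a-methyl-7-{2-[(triethylsilyl)oxy]propan-2-yl}octahydronaphthalen-2(1H)-one (trans-fused)
Conditions: Li (5 equiv), NH3 (l), THF, t-BuOH (1.0 equiv), −78 °C; then solid NH4Cl
Reagents that add atoms: none
Why: Dissolving-metal (Birch-type) conjugate reduction in which the disubstituted C3=C4 bond is reduced first, the single equivalent of tert-butanol reprotonates the dienolate so that the C1=C8a enone is reduced in turn, and axial protonation of the C8a carbanion should give the trans ring fusion while the final enolate shields the ketone from over-reduction.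

Step 7
Reactants: 11 (4aS,7R,8aS)-4a-methyl-7-{2-[(triethylsilyl)oxy]propan-2-yl}octahydronaphthalen-2(1H)-one
Product: 12 (2R,4aS,7R,8aS)-2,4a-dimethyl-7-{2-[(triethylsilyl)oxy]propan-2-yl}decahydronaphthalen-2-ol
Conditions: MeTi(OiPr)3 (2.5 equiv), Et2O, −20 °C to rt
Reagents that add atoms: methyltitanium triisopropoxide (C[Ti](OC(C)C)(OC(C)C)OC(C)C)
Why: Carbonyl methylation with a bulky organotitanium reagent, which should attack the conformationally locked C2 ketone along the equatorial trajectory and so give the axial C2 alcohol with equatorial methyl (2R), as known for steroid-like 3-ketones of trans-decalins.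

Step 8
Reactants: 12 (2R,4aS,7R,8aS)-2,4a-dimethyl-7-{2-[(triethylsilyl)oxy]propan-2-yl}decahydronaphthalen-2-ol; 13 3-chloro-4-fluorobenzaldehyde
Product: 14 3-chloro-4-{[(2R,4aS,7R,8aS)-2,4a-dimethyl-7-{2-[(triethylsilyl)oxy]propan-2-yl}decahydronaphthalen-2-yl]oxy}benzaldehyde
Conditions: KH (1.2 equiv), THF, 0 °C; then 13 (1.3 equiv), DMF, 0 to 40 °C
Reagents that add atoms: none
Why: Nucleophilic aromatic substitution (SNAr) in which the potassium tertiary alkoxide displaces the fluoride para to the formyl group via a Meisenheimer intermediate (fluoride leaving far faster than chloride), forming the hindered tertiary alkyl aryl ether with the C2 configuration retained because the alcohol C–O bond is never broken.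

Step 9
Reactants: 14 3-chloro-4-{[(2R,4aS,7R,8aS)-2,4a-dimethyl-7-{2-[(triethylsilyl)oxy]propan-2-yl}decahydronaphthalen-2-yl]oxy}benzaldehyde
Product: 16 1-(3-chloro-4-{[(2R,4aS,7R,8aS)-2,4a-dimethyl-7-{2-[(triethylsilyl)oxy]propan-2-yl}decahydronaphthalen-2-yl]oxy}phenyl)prop-2-en-1-yl methyl carbonate (both epimers at the carbinol carbon), via bromomagnesium allylic alkoxide 15 (not isolated)
Conditions: CH2=CHMgBr (1.3 equiv), THF, −78 °C; then ClCO2Me (2 equiv), −78 to 0 °C
Reagents that add atoms: vinylmagnesium bromide (C=C[Mg]Br); methyl chloroformate (COC(=O)Cl)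
Why: Grignard 1,2-addition to the aryl aldehyde followed by in situ O-acylation of the alkoxide; the new carbinol centre forms unselectively and is destroyed in the next step.

Step 10
Reactants: 16 1-(3-chloro-4-{[(2R,4aS,7R,8aS)-2,4a-dimethyl-7-{2-[(triethylsilyl)oxy]propan-2-yl}decahydronaphthalen-2-yl]oxy}phenyl)prop-2-en-1-yl methyl carbonate
Product: 17 4-allyl-2-chloro-1-{[(2R,4aS,7R,8aS)-2,4a-dimethyl-7-{2-[(triethylsilyl)oxy]propan-2-yl}decahydronaphthalen-2-yl]oxy}benzene
Conditions: Pd(OAc)2 (5 mol%), n-Bu3P (20 mol%), HCO2H, Et3N, THF, rt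
Reagents that add atoms: none
Why: Tsuji palladium-catalysed formate hydrogenolysis of an allylic carbonate, in which the 1-arylallyl palladium formate loses CO2 and delivers hydride to the more substituted (benzylic) terminus, which should give the terminal allyl arene and leave the aryl chloride untouched at room temperature.

Step 11
Reactants: 18 2-allyl-4-bromophenol
Product: 19 2-allyl-4-(4,4,5,5-tetramethyl-1,3,2-dioxaborolan-2-yl)phenol
Conditions: PdCl2(dppf) (3 mol%), B2pin2 (1.2 equiv), KOAc, dioxane, 85 °C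
Reagents that add atoms: bis(pinacolato)diboron (CC1(C)OB(OC1(C)C)B1OC(C)(C)C(C)(C)O1)
Why: Miyaura borylation of the aryl bromide under acetate conditions mild enough for the free phenol and the allyl group.

Step 12
Reactants: 17 4-allyl-2-chloro-1-{[(2R,4aS,7R,8aS)-2,4a-dimethyl-7-{2-[(triethylsilyl)oxy]propan-2-yl}decahydronaphthalen-2-yl]oxy}benzene; 19 2-allyl-4-(4,4,5,5-tetramethyl-1,3,2-dioxaborolan-2-yl)phenol
Product: 20 3',5-diallyl-2-{[(2R,4aS,7R,8aS)-2,4a-dimethyl-7-{2-[(triethylsilyl)oxy]propan-2-yl}decahydronaphthalen-2-yl]oxy}-[1,1'-biphenyl]-4'-ol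
Conditions: Pd(OAc)2 (5 mol%), SPhos (10 mol%), K3PO4, toluene–H2O, 90 °C
Reagents that add atoms: none
Why: Suzuki–Miyaura coupling in which the electron-rich biarylphosphine should allow oxidative addition into the hindered ortho-alkoxy aryl chloride, joining the two aromatic rings at the position fixed by the chlorine.

Step 13
Reactants: 20 3',5-diallyl-2-{[(2R,4aS,7R,8aS)-2,4a-dimethyl-7-{2-[(triethylsilyl)oxy]propan-2-yl}decahydronaphthalen-2-yl]oxy}-[1,1'-biphenyl]-4'-ol
Product: 21 3',5-diallyl-2-{[(2R,4aS,7R,8aS)-7-(2-hydroxypropan-2-yl)-2,4a-dimethyldecahydronaphthalen-2-yl]oxy}-[1,1'-biphenyl]-4'-ol (CNP0342687.1)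
Conditions: TBAF (3 equiv), THF, rt to 45 °C
Reagents that add atoms: none
Why: Fluoride-mediated desilylation of the tertiary triethylsilyl ether under non-acidic conditions that should spare the acid-labile tertiary alkyl aryl ether and both allyl groups.

**Compound list**

1 | 5-hydroxy-2-methylbenzaldehyde | Cc1ccc(O)cc1C=O | starting material
2 | 3-(triphenyl-λ5-phosphanylidene)oxolan-2-one | O=C1OCCC1=P(c1ccccc1)(c1ccccc1)c1ccccc1 | starting material
3 | (E)-3-[(5-hydroxy-2-methylphenyl)methylidene]oxolan-2-one | O=C1OCC/C1=C\c1cc(O)ccc1C | intermediate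
4 | (S)-3-[(5-hydroxy-2-methylphenyl)methyl]oxolan-2-one | O=C1OCC[C@@H]1Cc1cc(O)ccc1C | intermediate
5 | (S)-4-bromo-2-[(5-hydroxy-2-methylphenyl)methyl]butanoic acid (not isolated) | OC(=O)[C@H](CCBr)Cc1cc(O)ccc1C | intermediate
6 | methyl (S)-4-bromo-2-[(5-hydroxy-2-methylphenyl)methyl]butanoate | COC(=O)[C@H](CCBr)Cc1cc(O)ccc1C | intermediate
7 | bis(bromomagnesium) salt of (S)-5-bromo-3-[(5-hydroxy-2-methylphenyl)methyl]-2-methylpentan-2-ol (not isolated) | Cc1ccc(O[Mg]Br)cc1C[C@@H](CCBr)C(C)(C)O[Mg]Br | intermediate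
8 | triethyl{3-[(2S)-4-bromo-2-{2-[(triethylsilyl)oxy]propan-2-yl}butyl]-4-methylphenoxy}silane | Cc1ccc(O[Si](CC)(CC)CC)cc1C[C@@H](CCBr)C(C)(C)O[Si](CC)(CC)CC | intermediate
9 | tetrabutylammonium 3-[(2S)-4-bromo-2-{2-[(triethylsilyl)oxy]propan-2-yl}butyl]-4-methylphenoxide (not isolated) | Cc1ccc([O-])cc1C[C@@H](CCBr)C(C)(C)O[Si](CC)(CC)CC.CCCC[N+](CCCC)(CCCC)CCCC | intermediate
10 | (4aS,7R)-4a-methyl-7-{2-[(triethylsilyl)oxy]propan-2-yl}-5,6,7,8-tetrahydronaphthalen-2(4aH)-one | O=C1C=C2C[C@H](C(C)(C)O[Si](CC)(CC)CC)CC[C@@]2(C)C=C1 | intermediate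
11 | (4aS,7R,8aS)-4a-methyl-7-{2-[(triethylsilyl)oxy]propan-2-yl}octahydronaphthalen-2(1H)-one | O=C1CC[C@]2(C)CC[C@@H](C(C)(C)O[Si](CC)(CC)CC)C[C@H]2C1 | intermediate
12 | (2R,4aS,7R,8aS)-2,4a-dimethyl-7-{2-[(triethylsilyl)oxy]propan-2-yl}decahydronaphthalen-2-ol | O[C@]1(C)CC[C@]2(C)CC[C@@H](C(C)(C)O[Si](CC)(CC)CC)C[C@H]2C1 | intermediate
13 | 3-chloro-4-fluorobenzaldehyde | O=Cc1ccc(F)c(Cl)c1 | starting material
14 | 3-chloro-4-{[(2R,4aS,7R,8aS)-2,4a-dimethyl-7-{2-[(triethylsilyl)oxy]propan-2-yl}decahydronaphthalen-2-yl]oxy}benzaldehyde | O=Cc1ccc(O[C@]2(C)CC[C@]3(C)CC[C@@H](C(C)(C)O[Si](CC)(CC)CC)C[C@H]3C2)c(Cl)c1 | intermediate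
15 | bromomagnesium 1-(3-chloro-4-{[(2R,4aS,7R,8aS)-2,4a-dimethyl-7-{2-[(triethylsilyl)oxy]propan-2-yl}decahydronaphthalen-2-yl]oxy}phenyl)prop-2-en-1-olate, both epimers (not isolated) | C=CC(O[Mg]Br)c1ccc(O[C@]2(C)CC[C@]3(C)CC[C@@H](C(C)(C)O[Si](CC)(CC)CC)C[C@H]3C2)c(Cl)c1 | intermediate
16 | 1-(3-chloro-4-{[(2R,4aS,7R,8aS)-2,4a-dimethyl-7-{2-[(triethylsilyl)oxy]propan-2-yl}decahydronaphthalen-2-yl]oxy}phenyl)prop-2-en-1-yl methyl carbonate, both epimers at the carbinol carbon | C=CC(OC(=O)OC)c1ccc(O[C@]2(C)CC[C@]3(C)CC[C@@H](C(C)(C)O[Si](CC)(CC)CC)C[C@H]3C2)c(Cl)c1 | intermediate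
17 | 4-allyl-2-chloro-1-{[(2R,4aS,7R,8aS)-2,4a-dimethyl-7-{2-[(triethylsilyl)oxy]propan-2-yl}decahydronaphthalen-2-yl]oxy}benzene | C=CCc1ccc(O[C@]2(C)CC[C@]3(C)CC[C@@H](C(C)(C)O[Si](CC)(CC)CC)C[C@H]3C2)c(Cl)c1 | intermediate
18 | 2-allyl-4-bromophenol | C=CCc1cc(Br)ccc1O | starting material
19 | 2-allyl-4-(4,4,5,5-tetramethyl-1,3,2-dioxaborolan-2-yl)phenol | C=CCc1cc(B2OC(C)(C)C(C)(C)O2)ccc1O | intermediate
20 | 3',5-diallyl-2-{[(2R,4aS,7R,8aS)-2,4a-dimethyl-7-{2-[(triethylsilyl)oxy]propan-2-yl}decahydronaphthalen-2-yl]oxy}-[1,1'-biphenyl]-4'-ol | C=CCc1ccc(O[C@]2(C)CC[C@]3(C)CC[C@@H](C(C)(C)O[Si](CC)(CC)CC)C[C@H]3C2)c(-c2ccc(O)c(CC=C)c2)c1 | intermediate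
21 | 3',5-diallyl-2-{[(2R,4aS,7R,8aS)-7-(2-hydroxypropan-2-yl)-2,4a-dimethyldecahydronaphthalen-2-yl]oxy}-[1,1'-biphenyl]-4'-ol | C=CCc1ccc(O[C@]2(C)CC[C@]3(C)CC[C@@H](C(C)(C)O)C[C@H]3C2)c(-c2ccc(O)c(CC=C)c2)c1 | target

**Step count and risks**

Total step count: 13. Longest linear sequence: 12 steps (steps 1–10, 12 and 13; step 11 prepares the boronate separately).

Steps most likely to fail:

1. Step 5 (key step). The phenoxide may alkylate through the ortho carbon C1 with rearomatization, or oligomerize by intermolecular O-alkylation, instead of attacking through the methyl-bearing para carbon. The fallback blocks both ortho positions with a removable halogen. Setting out from 8, the aryl silyl ether alone is cleaved (K2CO3, MeOH, 0 °C, then AcOH) to 3-[(2S)-4-bromo-2-{2-[(triethylsilyl)oxy]propan-2-yl}butyl]-4-methylphenol F1. NBS (2.1 equiv) with catalytic i-Pr2NH in CH2Cl2 then brominates both positions ortho to the hydroxyl, giving 2,6-dibromo-3-[(2S)-4-bromo-2-{2-[(triethylsilyl)oxy]propan-2-yl}butyl]-4-methylphenol F2. With KOtBu (1.0 equiv) in t-BuOH at 80 °C under high dilution, this phenoxide can alkylate only through its para carbon and should give (4aS,7R)-1,3-dibromo-4a-methyl-7-{2-[(triethylsilyl)oxy]propan-2-yl}-5,6,7,8-tetrahydronaphthalen-2(4aH)-one F3. Li in NH3 with t-BuOH, using a larger excess of metal, reduces both ring A double bonds and cleaves both vinylic C–Br bonds, which brings the sequence back to the route at 11.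

2. Step 8. Substitution at the hindered axial tertiary alkoxide may be slow, and the aldehyde partner may be consumed by alkoxide-induced hydride transfer before the ether forms. The fallback uses a nitrile-activated fluoroarene that has no such pathway. Setting out from 12, the potassium alkoxide (KH, THF–DMF) is treated with 3-chloro-4-fluorobenzonitrile to give 3-chloro-4-{[(2R,4aS,7R,8aS)-2,4a-dimethyl-7-{2-[(triethylsilyl)oxy]propan-2-yl}decahydronaphthalen-2-yl]oxy}benzonitrile F4. Partial reduction with i-Bu2AlH in toluene at −78 °C and aqueous tartrate work-up then returns to the route at 14.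

3. Step 10. Hydride delivery to the allyl–palladium intermediate may lose regiocontrol, or a palladium hydride may move the double bond into conjugation with the arene. The fallback builds the allyl group by a benzylic substitution that involves no allyl–metal species. Setting out from 14, reduction with NaBH4 in MeOH at 0 °C gives (3-chloro-4-{[(2R,4aS,7R,8aS)-2,4a-dimethyl-7-{2-[(triethylsilyl)oxy]propan-2-yl}decahydronaphthalen-2-yl]oxy}phenyl)methanol F5. CBr4 and PPh3 in CH2Cl2 at 0 °C convert it into 4-(bromomethyl)-2-chloro-1-{[(2R,4aS,7R,8aS)-2,4a-dimethyl-7-{2-[(triethylsilyl)oxy]propan-2-yl}decahydronaphthalen-2-yl]oxy}benzene F6. Coupling with CH2=CHMgBr and CuI (10 mol%) in THF at −30 °C then comes back to the route at 17.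

**Further compounds**

F1 | step 5 | 3-[(2S)-4-bromo-2-{2-[(triethylsilyl)oxy]propan-2-yl}butyl]-4-methylphenol | Cc1ccc(O)cc1C[C@@H](CCBr)C(C)(C)O[Si](CC)(CC)CC
F2 | step 5 | 2,6-dibromo-3-[(2S)-4-bromo-2-{2-[(triethylsilyl)oxy]propan-2-yl}butyl]-4-methylphenol | Cc1cc(Br)c(O)c(Br)c1C[C@@H](CCBr)C(C)(C)O[Si](CC)(CC)CC
F3 | step 5 | (4aS,7R)-1,3-dibromo-4a-methyl-7-{2-[(triethylsilyl)oxy]propan-2-yl}-5,6,7,8-tetrahydronaphthalen-2(4aH)-one | O=C1C(Br)=C2C[C@H](C(C)(C)O[Si](CC)(CC)CC)CC[C@@]2(C)C=C1Br
F4 | step 8 | 3-chloro-4-{[(2R,4aS,7R,8aS)-2,4a-dimethyl-7-{2-[(triethylsilyl)oxy]propan-2-yl}decahydronaphthalen-2-yl]oxy}benzonitrile | N#Cc1ccc(O[C@]2(C)CC[C@]3(C)CC[C@@H](C(C)(C)O[Si](CC)(CC)CC)C[C@H]3C2)c(Cl)c1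
F5 | step 10 | (3-chloro-4-{[(2R,4aS,7R,8aS)-2,4a-dimethyl-7-{2-[(triethylsilyl)oxy]propan-2-yl}decahydronaphthalen-2-yl]oxy}phenyl)methanol | OCc1ccc(O[C@]2(C)CC[C@]3(C)CC[C@@H](C(C)(C)O[Si](CC)(CC)CC)C[C@H]3C2)c(Cl)c1
F6 | step 10 | 4-(bromomethyl)-2-chloro-1-{[(2R,4aS,7R,8aS)-2,4a-dimethyl-7-{2-[(triethylsilyl)oxy]propan-2-yl}decahydronaphthalen-2-yl]oxy}benzene | BrCc1ccc(O[C@]2(C)CC[C@]3(C)CC[C@@H](C(C)(C)O[Si](CC)(CC)CC)C[C@H]3C2)c(Cl)c1
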